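**Retrosynthetic overview**

1. Target 16 ⇐ acetylation of the axial alcohol 15 ⇐ hydride reduction of the 1,1-dimethyl enone 13 ⇐ double α′-methylation of enone 11. The isofraxidin ether is carried from step 1.
2. Enone 11 ⇐ trans-fused methoxy-enedione 8, by Stork–Danheiser transposition and removal of the α′-oxygen.
3. Key step: 8 ⇐ arene 5 + diene 4. 2-Methoxy-5-methylphenol is dearomatised to its p-quinone, which undergoes a catalyst-controlled endo Diels–Alder at the methyl-bearing C=C (sets C4a and C5); C8a is then epimerised.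
4. Diene 4 ⇐ isofraxidin 1 + (E)-enynol 2 (Mitsunobu, then Lindlar).
5. Ring order: ring A is the dearomatised arene; ring B is closed onto it by the cycloaddition.

Assumption: 1, 2 and 5 are purchased; Ar = 6,8-dimethoxy-2-oxo-2H-chromen-7-yl; locants follow the naphthalene skeleton (C1 = the later CMe2 carbon, C2 = the later acetoxy carbon, C4a = angular-methyl carbon, C5 = CH2OAr carbon, C8a = ring-fusion CH).

**Step 1**
Reactants: 1 isofraxidin (7-hydroxy-6,8-dimethoxy-2H-chromen-2-one); 2 (2E)-3-methylpent-2-en-4-yn-1-ol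
Product: 3 7-{[(2E)-3-methylpent-2-en-4-yn-1-yl]oxy}-6,8-dimethoxy-2H-chromen-2-one
Conditions: PPh3, DIAD, THF, 0 → 25 °C
Reagents that add atoms: none
Why: Mitsunobu etherification of the acidic phenol with the primary allylic alcohol proceeds by SN2 at CH2, so the E-alkene is kept and no stereocentre is formed.

**Step 2**
Reactants: 3 7-{[(2E)-3-methylpent-2-en-4-yn-1-yl]oxy}-6,8-dimethoxy-2H-chromen-2-one
Product: 4 6,8-dimethoxy-7-{[(2E)-3-methylpenta-2,4-dien-1-yl]oxy}-2H-chromen-2-one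
Conditions: H2 (1 atm), Pd/CaCO3 poisoned with Pb(OAc)2, quinoline, EtOAc, 25 °C, stopped after 1 equiv H2
Reagents that add atoms: none
Why: Lindlar semihydrogenation reduces only the terminal alkyne to the vinyl group, giving the (E)-diene with the CH2OAr group on the outside and leaving the coumarin C=C untouched.

**Step 3 (key step)**
Reactants: 5 2-methoxy-5-methylphenol; 4 6,8-dimethoxy-7-{[(2E)-3-methylpenta-2,4-dien-1-yl]oxy}-2H-chromen-2-one
Product: 8 (4aR,5R,8aR)-5-(ArOCH2)-2-methoxy-4a,6-dimethyl-4a,5,8,8a-tetrahydronaphthalene-1,4-dione (trans-fused), via 2-methoxy-5-methyl-1,4-benzoquinone 6 (not isolated), via cis-fused endo adduct 7 (not isolated)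
Conditions: 5 (1.5 equiv), O2 (1 atm), Co(salen) (C16H14CoN2O2, 5 mol %), MeCN, 25 °C; solvent switch to CH2Cl2 through a MgSO4/SiO2 plug under Ar; then 4, (S)-1-(2-methylphenyl)-3,3-diphenyltetrahydro-1H,3H-pyrrolo[1,2-c][1,3,2]oxazaborole·HNTf2 (20 mol %), CH2Cl2, −78 → −40 °C; then Et3N, DBU (0.3 equiv), 25 °C
Reagents that add atoms: dioxygen (O=O)
Why: Proposed new method: aerobic Co(salen) oxidation (closest known type: salcomine oxidation of para-unsubstituted phenols to p-quinones) dearomatises 5 to 6, whose more basic vinylogous-ester carbonyl C4=O is bound by the monodentate chiral boron Lewis acid (closest known type: oxazaborolidinium-catalysed quinone Diels–Alder), so that the unsubstituted terminus of 4 attacks the β-carbon C6–H and the CH2OAr-bearing terminus bonds to the methyl-bearing C5 in an endo transition state on the face left open by the catalyst, which sets C4a and C5 with CH2OAr trans to the angular methyl, and DBU then epimerises C8a next to the C1 ketone to the trans-fused dione, as is usual for methoxytoluquinone–diene adducts.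

**Step 4**
Reactants: 8 (4aR,5R,8aR)-5-(ArOCH2)-2-methoxy-4a,6-dimethyl-4a,5,8,8a-tetrahydronaphthalene-1,4-dione
Product: 10 (4aR,5R,8aR)-1-hydroxy-5-(ArOCH2)-4a,6-dimethyl-4a,5,8,8a-tetrahydronaphthalen-2(1H)-one (C1 epimers), via allylic diol 9 (not isolated)
Conditions: NaBH4, CeCl3·7H2O, MeOH–CH2Cl2, −40 → 0 °C; then 1 M HCl, THF, 0 → 25 °C
Reagents that add atoms: water (O)
Why: Luche 1,2-reduction of both carbonyls gives diol 9, and aqueous acid hydrolyses the enol ether with loss of the C4 hydroxyl (Stork–Danheiser transposition) to the 1-hydroxy enone, after which C8a can no longer epimerise and the C1 carbinol configuration is irrelevant.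

**Step 5**
Reactants: 10 (4aR,5R,8aR)-1-hydroxy-5-(ArOCH2)-4a,6-dimethyl-4a,5,8,8a-tetrahydronaphthalen-2(1H)-one
Product: 11 (4aR,5R,8aS)-5-(ArOCH2)-4a,6-dimethyl-4a,5,8,8a-tetrahydronaphthalen-2(1H)-one
Conditions: SmI2 (2.5 equiv), THF–MeOH, −78 °C
Reagents that add atoms: none
Why: Electron transfer from SmI2 to the α-hydroxy ketone gives a ketyl that expels the C1 oxygen, and the samarium enolate is protonated by MeOH (SmI2 α-deoxygenation), which at −78 °C is faster than reduction of the enone or the coumarin.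

**Step 6**
Reactants: 11 (4aR,5R,8aS)-5-(ArOCH2)-4a,6-dimethyl-4a,5,8,8a-tetrahydronaphthalen-2(1H)-one
Product: 13 (4aS,5R,8aR)-5-(ArOCH2)-1,1,4a,6-tetramethyl-4a,5,8,8a-tetrahydronaphthalen-2(1H)-one, via monomethyl enone 12 (not isolated)
Conditions: LiN(SiMe3)2 (1.2 equiv), MeI, THF–DMPU, −78 → 0 °C; second charge of LiN(SiMe3)2 (1.3 equiv) and MeI in the same flask
Reagents that add atoms: iodomethane (CI)
Why: C1 is the only enolisable position (C3 is vinylic and the γ-carbon C4a is quaternary), so two successive kinetic enolate C-methylations build the gem-dimethyl group.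

**Step 7**
Reactants: 13 (4aS,5R,8aR)-5-(ArOCH2)-1,1,4a,6-tetramethyl-4a,5,8,8a-tetrahydronaphthalen-2(1H)-one
Product: 15 (2R,4aS,5R,8aR)-5-(ArOCH2)-1,1,4a,6-tetramethyl-1,2,3,4,4a,5,8,8a-octahydronaphthalen-2-ol, via saturated ketone 14 (not isolated)
Conditions: K[(s-Bu)3BH] (3 equiv), t-BuOH (1 equiv), THF, −78 → −20 °C; aqueous NH4Cl work-up
Reagents that add atoms: none
Why: The bulky hydride adds 1,4 to the β-unsubstituted enone (conjugate reduction), t-BuOH releases ketone 14, and a second hydride attacks the 1,1-dimethyl ketone from the equatorial side, so the new C2 alcohol is axial (2R, cis to H-8a and CH2OAr), as is general for 4,4-dimethyl-3-oxo terpenoids.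

**Step 8**
Reactants: 15 (2R,4aS,5R,8aR)-5-(ArOCH2)-1,1,4a,6-tetramethyl-1,2,3,4,4a,5,8,8a-octahydronaphthalen-2-ol
Product: 16 (2R,4aS,5R,8aR)-5-(ArOCH2)-1,1,4a,6-tetramethyl-1,2,3,4,4a,5,8,8a-octahydronaphthalen-2-yl acetate (target)
Conditions: Ac2O, DMAP, pyridine, 40 °C
Reagents that add atoms: acetic anhydride (CC(=O)OC(C)=O)
Why: DMAP-catalysed O-acylation of the hindered axial alcohol proceeds with retention at C2 and gives the target.

**Compound list**

1 | isofraxidin, 7-hydroxy-6,8-dimethoxy-2H-chromen-2-one | COc1cc2ccc(=O)oc2c(OC)c1O | starting material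
2 | (2E)-3-methylpent-2-en-4-yn-1-ol | C#C/C(C)=C/CO | starting material
3 | 7-{[(2E)-3-methylpent-2-en-4-yn-1-yl]oxy}-6,8-dimethoxy-2H-chromen-2-one | COc1cc2ccc(=O)oc2c(OC)c1OC/C=C(\C)C#C | intermediate
4 | 6,8-dimethoxy-7-{[(2E)-3-methylpenta-2,4-dien-1-yl]oxy}-2H-chromen-2-one | COc1cc2ccc(=O)oc2c(OC)c1OC/C=C(\C)C=C | intermediate
5 | 2-methoxy-5-methylphenol | COc1ccc(C)cc1O | starting material
6 | 2-methoxy-5-methylcyclohexa-2,5-diene-1,4-dione | COC1=CC(=O)C(C)=CC1=O | intermediate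
7 | (4aR,5R,8aS)-5-{[(6,8-dimethoxy-2-oxo-2H-chromen-7-yl)oxy]methyl}-2-methoxy-4a,6-dimethyl-4a,5,8,8a-tetrahydronaphthalene-1,4-dione (cis-fused) | COc1cc2ccc(=O)oc2c(OC)c1OC[C@@H]1C(C)=CC[C@@H]2C(=O)C(OC)=CC(=O)[C@]12C | intermediate
8 | (4aR,5R,8aR)-5-{[(6,8-dimethoxy-2-oxo-2H-chromen-7-yl)oxy]methyl}-2-methoxy-4a,6-dimethyl-4a,5,8,8a-tetrahydronaphthalene-1,4-dione (trans-fused) | COc1cc2ccc(=O)oc2c(OC)c1OC[C@@H]1C(C)=CC[C@H]2C(=O)C(OC)=CC(=O)[C@]12C | intermediate
9 | (4aR,5R,8aR)-5-{[(6,8-dimethoxy-2-oxo-2H-chromen-7-yl)oxy]methyl}-2-methoxy-4a,6-dimethyl-1,4,4a,5,8,8a-hexahydronaphthalene-1,4-diol (carbinol epimers) | COc1cc2ccc(=O)oc2c(OC)c1OC[C@@H]1C(C)=CC[C@H]2C(O)C(OC)=CC(O)[C@]12C | intermediate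
10 | (4aR,5R,8aR)-1-hydroxy-5-{[(6,8-dimethoxy-2-oxo-2H-chromen-7-yl)oxy]methyl}-4a,6-dimethyl-4a,5,8,8a-tetrahydronaphthalen-2(1H)-one (C1 epimers) | COc1cc2ccc(=O)oc2c(OC)c1OC[C@@H]1C(C)=CC[C@H]2C(O)C(=O)C=C[C@]12C | intermediate
11 | (4aR,5R,8aS)-5-{[(6,8-dimethoxy-2-oxo-2H-chromen-7-yl)oxy]methyl}-4a,6-dimethyl-4a,5,8,8a-tetrahydronaphthalen-2(1H)-one | COc1cc2ccc(=O)oc2c(OC)c1OC[C@@H]1C(C)=CC[C@H]2CC(=O)C=C[C@]12C | intermediate
12 | (4aS,5R,8aS)-5-{[(6,8-dimethoxy-2-oxo-2H-chromen-7-yl)oxy]methyl}-1,4a,6-trimethyl-4a,5,8,8a-tetrahydronaphthalen-2(1H)-one (C1 epimers) | COc1cc2ccc(=O)oc2c(OC)c1OC[C@@H]1C(C)=CC[C@H]2C(C)C(=O)C=C[C@]12C | intermediate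
13 | (4aS,5R,8aR)-5-{[(6,8-dimethoxy-2-oxo-2H-chromen-7-yl)oxy]methyl}-1,1,4a,6-tetramethyl-4a,5,8,8a-tetrahydronaphthalen-2(1H)-one | COc1cc2ccc(=O)oc2c(OC)c1OC[C@@H]1C(C)=CC[C@H]2C(C)(C)C(=O)C=C[C@]12C | intermediate
14 | (4aS,5R,8aR)-5-{[(6,8-dimethoxy-2-oxo-2H-chromen-7-yl)oxy]methyl}-1,1,4a,6-tetramethyl-3,4,4a,5,8,8a-hexahydronaphthalen-2(1H)-one | COc1cc2ccc(=O)oc2c(OC)c1OC[C@@H]1C(C)=CC[C@H]2C(C)(C)C(=O)CC[C@]12C | intermediate
15 | (2R,4aS,5R,8aR)-5-{[(6,8-dimethoxy-2-oxo-2H-chromen-7-yl)oxy]methyl}-1,1,4a,6-tetramethyl-1,2,3,4,4a,5,8,8a-octahydronaphthalen-2-ol | COc1cc2ccc(=O)oc2c(OC)c1OC[C@@H]1C(C)=CC[C@H]2C(C)(C)[C@H](O)CC[C@]12C | intermediate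
16 | (2R,4aS,5R,8aR)-5-{[(6,8-dimethoxy-2-oxo-2H-chromen-7-yl)oxy]methyl}-1,1,4a,6-tetramethyl-1,2,3,4,4a,5,8,8a-octahydronaphthalen-2-yl acetate | COc1cc2ccc(=O)oc2c(OC)c1OC[C@@H]1C(C)=CC[C@H]2C(C)(C)[C@H](OC(C)=O)CC[C@]12C | target

**Totals**

Total step count: 8. Longest linear sequence: 8 steps (1 → 3 → 4 → 8 → 10 → 11 → 13 → 15 → 16); arene 5 enters directly in step 3.

**Steps most likely to fail, with fallbacks**

Step 3 is the largest risk. The regiochemistry needs the Lewis acid to sit only on the vinylogous-ester carbonyl, the facial control of this binding mode has no direct precedent, and the sense of induction must be checked on the first run (the antipodal catalyst is equally accessible). The coumarin carbonyl and the allylic aryl ether can also compete for or be ionised by the acid, and cobalt residues or water carried over from the oxidation can quench the catalyst. The fallback sets out from 4 and comes back at 11, and changes both the dienophile class and the way ring A is closed. Commercial ethyl (2-methyl-1,3-dioxolan-2-yl)acetate is reduced with i-Bu2AlH at −78 °C to (2-methyl-1,3-dioxolan-2-yl)acetaldehyde F1. Wittig reaction of F1 with 2-(triphenylphosphoranylidene)propanal gives (2E)-2-methyl-4-(2-methyl-1,3-dioxolan-2-yl)but-2-enal F2. The same oxazaborolidinium salt, now binding the formyl group of an α-methyl enal (a well-established mode), catalyses the endo Diels–Alder of F2 with 4 to (1S,2R,6S)-2-(ArOCH2)-1,3-dimethyl-6-[(2-methyl-1,3-dioxolan-2-yl)methyl]cyclohex-3-ene-1-carbaldehyde F3. The E-dienophile gives the trans relation of the two ring A arms directly, so no epimerisation is needed. Aqueous TsOH unmasks (1S,2R,6S)-2-(ArOCH2)-1,3-dimethyl-6-(2-oxopropyl)cyclohex-3-ene-1-carbaldehyde F4, and pyrrolidinium acetate closes ring A by intramolecular aldol condensation to 11.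

Step 5 is the second risk: SmI2 may reduce the free α′-hydroxy enone sluggishly, or attack the enone or the coumarin instead. The fallback sets out from 8 and comes back at 13, and builds the gem-dimethyl group by reductive methylation instead of deoxygenation and alkylation. Methylenation of the C1 ketone of 8 with Zn, CH2Br2 and TiCl4 (inert to the vinylogous ester and the lactone) gives the 1-methylidene analogue of 8, (C1=O replaced by C=CH2, configuration unchanged) F5. Luche reduction of the remaining carbonyl and acid hydrolysis give (4aS,5R,8aR)-5-(ArOCH2)-4a,6-dimethyl-1-methylidene-4a,5,8,8a-tetrahydronaphthalen-2(1H)-one F6. Li[(s-Bu)3BH] then adds 1,4 to the unhindered exocyclic enone at −78 °C, and trapping the enolate with MeI gives 13.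

Step 7 is the third risk: the borohydride may attack the coumarin, give 1,2- instead of 1,4-reduction, or give incomplete axial selectivity. The fallback sets out from 13 and comes back at 15, and replaces the boron hydride by two catalytic reductions. Conjugate reduction with [(Ph3P)CuH]6 gives isolated 14, and axial-selective iridium-catalysed transfer hydrogenation (H2IrCl6, P(OMe)3, aqueous 2-propanol, reflux) gives 15. This fallback makes no compound outside the list (F0).

**Further compounds**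

F1 | step 3 | (2-methyl-1,3-dioxolan-2-yl)acetaldehyde | CC1(CC=O)OCCO1
F2 | step 3 | (2E)-2-methyl-4-(2-methyl-1,3-dioxolan-2-yl)but-2-enal | O=C/C(C)=C/CC1(C)OCCO1
F3 | step 3 | (1S,2R,6S)-2-{[(6,8-dimethoxy-2-oxo-2H-chromen-7-yl)oxy]methyl}-1,3-dimethyl-6-[(2-methyl-1,3-dioxolan-2-yl)methyl]cyclohex-3-ene-1-carbaldehyde | COc1cc2ccc(=O)oc2c(OC)c1OC[C@@H]1C(C)=CC[C@@H](CC2(C)OCCO2)[C@]1(C)C=O
F4 | step 3 | (1S,2R,6S)-2-{[(6,8-dimethoxy-2-oxo-2H-chromen-7-yl)oxy]methyl}-1,3-dimethyl-6-(2-oxopropyl)cyclohex-3-ene-1-carbaldehyde | COc1cc2ccc(=O)oc2c(OC)c1OC[C@@H]1C(C)=CC[C@@H](CC(C)=O)[C@]1(C)C=O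
F5 | step 5 | 1-methylidene analogue of 8 (C1=O replaced by C=CH2, trans-fused, configuration as in 8) | COc1cc2ccc(=O)oc2c(OC)c1OC[C@@H]1C(C)=CC[C@H]2C(=C)C(OC)=CC(=O)[C@]12C
F6 | step 5 | (4aS,5R,8aR)-5-{[(6,8-dimethoxy-2-oxo-2H-chromen-7-yl)oxy]methyl}-4a,6-dimethyl-1-methylidene-4a,5,8,8a-tetrahydronaphthalen-2(1H)-one | COc1cc2ccc(=O)oc2c(OC)c1OC[C@@H]1C(C)=CC[C@H]2C(=C)C(=O)C=C[C@]12C
F0 | step 7 | none | none
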